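**Plan**

1. Retrosynthesis: the three MOM ethers and a temporary C4 ketone are put back first. The C2–C3 bond is then cut by a retro-Petasis–Ferrier step to a cyclic enol formal in which C2 bridges O1 and the C4 enol oxygen. Removing C2 and cutting C3–C1' (ketone α-arylation) leaves a methyl ketone and an aryl bromide with the same 2-prenylresorcinol skeleton, and the ketone is itself cut back to that bromide.
2. Enabling feature: rings A and B carry the identical 2,4-dioxygenated 3-prenylphenyl pattern, and C3 lies between C1' of ring B and the ring A benzylic carbon C4. With C4 as a ketone, its enol oxygen and O1 are 1,5-related, so one formaldehyde carbon (C2) can be tied to both oxygens and then moved from oxygen to C3.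
3. Forward order: resorcinol → bis-MOM ether → prenylation between the oxygens → aryl bromide (ring B half) → part of it converted into the methyl ketone (ring A half) → α-arylation joins the chain (C3–C1') → O1 freed → 1,3-benzodioxine enol formal → Lewis-acid ionisation and C2–C3 closure give the pyranone ring (isoflavanone).
4. Stereochemistry: C3 is formed racemic and kept epimerisable by the C4 ketone. Ru-catalysed asymmetric transfer hydrogenation with dynamic kinetic resolution ((R,R)-TsDPEN ligand) sets 3R together with a temporary 4R carbinol. Radical deoxygenation at C4 and MOM removal finish the route without touching C3.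

Key step: step 8

Abbreviations: MOM = methoxymethyl; prenyl = 3-methylbut-2-en-1-yl.

**Route**

Step 1
Reactants: 1 resorcinol
Product: 2 1,3-bis(methoxymethoxy)benzene
Conditions: NaH (2.4 equiv), MOMCl (2.4 equiv), DMF, 0 °C to rt
Reagents that add atoms: chloromethyl methyl ether, COCCl
Why: Williamson-type O-alkylation of the bis-phenoxide installs two acetal protecting groups that also serve as directing groups for the later metalations.

Step 2
Reactants: 2 1,3-bis(methoxymethoxy)benzene
Product: 4 1,3-bis(methoxymethoxy)-2-prenylbenzene, via aryllithium 3 (not isolated)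
Conditions: n-BuLi (1.1 equiv), THF, 0 °C to rt; then CuI (10 mol %), prenyl bromide (1.2 equiv), −20 °C to rt
Reagents that add atoms: 1-bromo-3-methylbut-2-ene (prenyl bromide), CC(C)=CCBr
Why: Directed ortho-metalation takes place at the doubly chelated position between the two MOM ethers, and the aryllithium is alkylated at the primary carbon of prenyl bromide under copper catalysis (SN2 without allylic transposition).

Step 3
Reactants: 4 1,3-bis(methoxymethoxy)-2-prenylbenzene
Product: 6 1-bromo-2,4-bis(methoxymethoxy)-3-prenylbenzene, via aryllithium 5 (not isolated)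
Conditions: n-BuLi (1.2 equiv), TMEDA (1.2 equiv), THF, −20 to 0 °C; then BrCH2CH2Br (1.5 equiv), −78 °C to rt
Reagents that add atoms: 1,2-dibromoethane, BrCCBr
Why: A second directed ortho-metalation occurs ortho to one MOM ether (the two open ortho positions are equivalent), and bromine transfer from 1,2-dibromoethane to the aryllithium should give the aryl bromide without exposing the prenyl double bond to electrophilic bromine.

Step 4
Reactants: 6 1-bromo-2,4-bis(methoxymethoxy)-3-prenylbenzene
Product: 8 1-[2,4-bis(methoxymethoxy)-3-prenylphenyl]ethan-1-one, via enol ether 7 (not isolated)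
Conditions: tributyl(1-ethoxyethenyl)stannane (1.2 equiv), Pd(PPh3)4 (5 mol %), toluene, 100 °C; then aq HCl (0.1 M), THF, 0 °C, 15 min
Reagents that add atoms: tributyl(1-ethoxyethenyl)stannane, CCCC[Sn](CCCC)(CCCC)C(=C)OCC; water, O
Why: Kosugi–Migita–Stille coupling of the aryl bromide with the 1-ethoxyvinyl stannane (an acetyl anion equivalent) gives the α-ethoxystyrene, whose hydrolysis in dilute acid is far faster than cleavage of the aryl MOM acetals and should give the methyl ketone.

Step 5
Reactants: 8 1-[2,4-bis(methoxymethoxy)-3-prenylphenyl]ethan-1-one; 6 1-bromo-2,4-bis(methoxymethoxy)-3-prenylbenzene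
Product: 9 1,2-bis[2,4-bis(methoxymethoxy)-3-prenylphenyl]ethan-1-one
Conditions: Pd2(dba)3 (2 mol %), Xantphos (5 mol %), NaOtBu (2.2 equiv), toluene, 80 °C
Reagents that add atoms: none
Why: Palladium-catalysed α-arylation of the methyl ketone enolate joins the two identical aryl units through C3–C1', with mono-arylation favoured by the ortho-substituted bromide and the hindered, less nucleophilic product enolate.

Step 6
Reactants: 9 1,2-bis[2,4-bis(methoxymethoxy)-3-prenylphenyl]ethan-1-one
Product: 10 2-[2,4-bis(methoxymethoxy)-3-prenylphenyl]-1-[2-hydroxy-4-(methoxymethoxy)-3-prenylphenyl]ethan-1-one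
Conditions: HCl (0.3 M) in MeOH–THF, 0 °C to rt, stopped at mono-cleavage
Reagents that add atoms: none
Why: Acid-catalysed acetal methanolysis should be fastest for the MOM ether ortho to the ketone, whose carbonyl relays the proton to the aryl oxygen through a six-membered hydrogen bond and stabilises the chelated phenol, so that O1 alone is set free.

Step 7
Reactants: 10 2-[2,4-bis(methoxymethoxy)-3-prenylphenyl]-1-[2-hydroxy-4-(methoxymethoxy)-3-prenylphenyl]ethan-1-one
Product: 12 (4Z)-4-{[2,4-bis(methoxymethoxy)-3-prenylphenyl]methylidene}-7-(methoxymethoxy)-8-prenyl-4H-1,3-benzodioxine, via chloromethyl ether 11 (not isolated)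
Conditions: BrCH2Cl (10 equiv), Cs2CO3 (3 equiv), DMF (0.02 M), 60 °C
Reagents that add atoms: bromochloromethane, ClCBr
Why: Double Williamson O-alkylation (methylene acetal formation) is expected, the phenoxide displacing bromide first and the hard chloromethyl ether then alkylating the caesium enolate on oxygen by 6-exo-tet closure, which ties O1 and the enol oxygen to the future C2 and places the aryl group of the Z enol ether away from the peri hydrogen.

Step 8
Reactants: 12 (4Z)-4-{[2,4-bis(methoxymethoxy)-3-prenylphenyl]methylidene}-7-(methoxymethoxy)-8-prenyl-4H-1,3-benzodioxine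
Product: 14 rac-3-[2,4-bis(methoxymethoxy)-3-prenylphenyl]-7-(methoxymethoxy)-8-prenyl-2,3-dihydro-4H-chromen-4-one, via oxocarbenium enolate ion pair 13 (not isolated)
Conditions: Me2AlCl (2.5 equiv), CH2Cl2, −78 to −30 °C; aq NaHCO3
Reagents that add atoms: none
Why: Proposed new method: Me2AlCl binds the enol-ether oxygen and ionises its bond to the acetal carbon, giving a contact ion pair of an aluminium enolate and an aryloxy-stabilised oxocarbenium ion (O1=C2) that recombines at carbon to form C2–C3; the closest known reaction is the Petasis–Ferrier rearrangement of 4-alkylidene-1,3-dioxanes to tetrahydropyran-4-ones, which has not been shown for a benzo-fused formaldehyde acetal. The pyranone ring closes in the 6-(enolendo)-endo-trig mode, since both enolate carbons and the O1=C2 unit lie inside the new ring. The new stereocentre C3 is formed without control, which is intended, because it stays epimerisable next to the ketone and is set in step 9. The step needs ionisation of the O(enol)–C2 bond in preference to O1–C2 or the MOM acetals, recombination at carbon instead of oxygen, and capture by the enolate instead of the C8 prenyl double bond. The first should be secured by the conjugated aryl ketone enolate as leaving group and the low temperature, the second because O-recombination only returns 12 whereas C–C formation is irreversible, and the third because the enolate carbon is held 1,6 to C2 in the ion pair and is far more nucleophilic than a trisubstituted alkene.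

Step 9
Reactants: 14 rac-3-[2,4-bis(methoxymethoxy)-3-prenylphenyl]-7-(methoxymethoxy)-8-prenyl-2,3-dihydro-4H-chromen-4-one
Product: 15 (3R,4R)-3-[2,4-bis(methoxymethoxy)-3-prenylphenyl]-7-(methoxymethoxy)-8-prenyl-3,4-dihydro-2H-chromen-4-ol (cis)
Conditions: RuCl[(R,R)-TsDPEN](p-cymene) (2 mol %), HCO2H–Et3N (5:2), EtOAc, 40 °C
Reagents that add atoms: none
Why: In this Noyori–Ikariya asymmetric transfer hydrogenation with dynamic kinetic resolution, C3 should epimerise through the enol faster than the slow-reacting enantiomer is reduced, the (R,R)-catalyst delivers hydride to give the 4R carbinol, and hydride approach anti to the C3 aryl group makes the product cis, which fixes C3 as 3R.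

Step 10
Reactants: 15 (3R,4R)-3-[2,4-bis(methoxymethoxy)-3-prenylphenyl]-7-(methoxymethoxy)-8-prenyl-3,4-dihydro-2H-chromen-4-ol
Product: 16 O-[(3R,4R)-3-[2,4-bis(methoxymethoxy)-3-prenylphenyl]-7-(methoxymethoxy)-8-prenyl-3,4-dihydro-2H-chromen-4-yl] 1H-imidazole-1-carbothioate
Conditions: 1,1'-thiocarbonyldiimidazole (2 equiv), DMAP (0.2 equiv), ClCH2CH2Cl, 60 °C
Reagents that add atoms: 1,1'-thiocarbonyldiimidazole, S=C(n1ccnc1)n1ccnc1
Why: Thioacylation of the secondary benzylic alcohol gives the thiocarbonyl derivative needed for Barton–McCombie deoxygenation, and thermal syn-elimination is disfavoured because the C3 hydrogen is trans to the C4 oxygen in the cis isomer.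

Step 11
Reactants: 16 O-[(3R,4R)-3-[2,4-bis(methoxymethoxy)-3-prenylphenyl]-7-(methoxymethoxy)-8-prenyl-3,4-dihydro-2H-chromen-4-yl] 1H-imidazole-1-carbothioate
Product: 17 (3R)-3-[2,4-bis(methoxymethoxy)-3-prenylphenyl]-7-(methoxymethoxy)-8-prenyl-3,4-dihydro-2H-chromene
Conditions: Bu3SnH (2 equiv), AIBN (0.2 equiv), toluene, 90 °C
Reagents that add atoms: none
Why: In this Barton–McCombie radical deoxygenation the stannyl radical adds to sulfur, the benzylic C4–O bond fragments and the C4 radical takes hydrogen from Bu3SnH, which should leave the C3 stereocentre and both prenyl double bonds untouched.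

Step 12
Reactants: 17 (3R)-3-[2,4-bis(methoxymethoxy)-3-prenylphenyl]-7-(methoxymethoxy)-8-prenyl-3,4-dihydro-2H-chromene
Product: 18 Kanzonol X, 4-[(3R)-7-hydroxy-8-prenyl-3,4-dihydro-2H-chromen-3-yl]-2-prenylbenzene-1,3-diol
Conditions: HCl (1 M) in MeOH–THF, 40 °C
Reagents that add atoms: none
Why: Acid-catalysed methanolysis of the three aryl MOM acetals under mild conditions should release the phenols while the prenyl groups and the C3 stereocentre, which is not acidic, remain intact.

**Compound list**

1 | resorcinol (benzene-1,3-diol) | Oc1cccc(O)c1 | starting material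
2 | 1,3-bis(methoxymethoxy)benzene | COCOc1cccc(OCOC)c1 | intermediate
3 | [2,6-bis(methoxymethoxy)phenyl]lithium | [Li]c1c(OCOC)cccc1OCOC | intermediate
4 | 1,3-bis(methoxymethoxy)-2-(3-methylbut-2-en-1-yl)benzene | COCOc1cccc(OCOC)c1CC=C(C)C | intermediate
5 | [2,4-bis(methoxymethoxy)-3-(3-methylbut-2-en-1-yl)phenyl]lithium | [Li]c1ccc(OCOC)c(CC=C(C)C)c1OCOC | intermediate
6 | 1-bromo-2,4-bis(methoxymethoxy)-3-(3-methylbut-2-en-1-yl)benzene | Brc1ccc(OCOC)c(CC=C(C)C)c1OCOC | intermediate
7 | 1-(1-ethoxyethenyl)-2,4-bis(methoxymethoxy)-3-(3-methylbut-2-en-1-yl)benzene | C=C(OCC)c1ccc(OCOC)c(CC=C(C)C)c1OCOC | intermediate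
8 | 1-[2,4-bis(methoxymethoxy)-3-(3-methylbut-2-en-1-yl)phenyl]ethan-1-one | CC(=O)c1ccc(OCOC)c(CC=C(C)C)c1OCOC | intermediate
9 | 1,2-bis[2,4-bis(methoxymethoxy)-3-(3-methylbut-2-en-1-yl)phenyl]ethan-1-one | O=C(Cc1ccc(OCOC)c(CC=C(C)C)c1OCOC)c1ccc(OCOC)c(CC=C(C)C)c1OCOC | intermediate
10 | 2-[2,4-bis(methoxymethoxy)-3-(3-methylbut-2-en-1-yl)phenyl]-1-[2-hydroxy-4-(methoxymethoxy)-3-(3-methylbut-2-en-1-yl)phenyl]ethan-1-one | O=C(Cc1ccc(OCOC)c(CC=C(C)C)c1OCOC)c1ccc(OCOC)c(CC=C(C)C)c1O | intermediate
11 | 2-[2,4-bis(methoxymethoxy)-3-(3-methylbut-2-en-1-yl)phenyl]-1-[2-(chloromethoxy)-4-(methoxymethoxy)-3-(3-methylbut-2-en-1-yl)phenyl]ethan-1-one | O=C(Cc1ccc(OCOC)c(CC=C(C)C)c1OCOC)c1ccc(OCOC)c(CC=C(C)C)c1OCCl | intermediate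
12 | (4Z)-4-{[2,4-bis(methoxymethoxy)-3-(3-methylbut-2-en-1-yl)phenyl]methylidene}-7-(methoxymethoxy)-8-(3-methylbut-2-en-1-yl)-4H-1,3-benzodioxine | C1Oc2c(CC=C(C)C)c(OCOC)ccc2/C(=C/c2ccc(OCOC)c(CC=C(C)C)c2OCOC)O1 | intermediate
13 | ring-opened ion pair: (Z)-chlorodimethylaluminate enolate of the aryl benzyl ketone, carrying an O-methylideneoxonium group on the ring A oxygen | C=[O+]c1c(CC=C(C)C)c(OCOC)ccc1/C(O[Al-](C)(C)Cl)=C/c1ccc(OCOC)c(CC=C(C)C)c1OCOC | intermediate
14 | rac-3-[2,4-bis(methoxymethoxy)-3-(3-methylbut-2-en-1-yl)phenyl]-7-(methoxymethoxy)-8-(3-methylbut-2-en-1-yl)-2,3-dihydro-4H-chromen-4-one | O=C1c2ccc(OCOC)c(CC=C(C)C)c2OCC1c1ccc(OCOC)c(CC=C(C)C)c1OCOC | intermediate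
15 | (3R,4R)-3-[2,4-bis(methoxymethoxy)-3-(3-methylbut-2-en-1-yl)phenyl]-7-(methoxymethoxy)-8-(3-methylbut-2-en-1-yl)-3,4-dihydro-2H-chromen-4-ol | CC(C)=CCc1c(OCOC)ccc([C@@H]2COc3c(ccc(OCOC)c3CC=C(C)C)[C@@H]2O)c1OCOC | intermediate
16 | O-[(3R,4R)-3-[2,4-bis(methoxymethoxy)-3-(3-methylbut-2-en-1-yl)phenyl]-7-(methoxymethoxy)-8-(3-methylbut-2-en-1-yl)-3,4-dihydro-2H-chromen-4-yl] 1H-imidazole-1-carbothioate | CC(C)=CCc1c(OCOC)ccc([C@@H]2COc3c(ccc(OCOC)c3CC=C(C)C)[C@@H]2OC(=S)n2ccnc2)c1OCOC | intermediate
17 | (3R)-3-[2,4-bis(methoxymethoxy)-3-(3-methylbut-2-en-1-yl)phenyl]-7-(methoxymethoxy)-8-(3-methylbut-2-en-1-yl)-3,4-dihydro-2H-chromene | CC(C)=CCc1c(OCOC)ccc([C@@H]2COc3c(ccc(OCOC)c3CC=C(C)C)C2)c1OCOC | intermediate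
18 | Kanzonol X, 4-[(3R)-7-hydroxy-8-(3-methylbut-2-en-1-yl)-3,4-dihydro-2H-chromen-3-yl]-2-(3-methylbut-2-en-1-yl)benzene-1,3-diol | CC(C)=CCc1c(O)ccc([C@@H]2COc3c(ccc(O)c3CC=C(C)C)C2)c1O | target

**Step count and risks**

Total step count: 12. Longest linear sequence: 12 steps (steps 1 to 12; bromide 6 from step 3 enters twice, in step 4 and again in step 5).

Steps most likely to fail:

Step 8. The Lewis acid may ionise the MOM acetals instead of the enol formal, or the oxocarbenium ion may be captured by the neighbouring C8 prenyl double bond (Prins-type closure) before it recombines with the enolate. The fallback uses the classical isoflavanone annulation and sets out from 10. Heating 10 with paraformaldehyde and Et2NH in MeOH should give the Mannich base F1, which loses the amine to the α-methylene ketone F2. Intramolecular oxa-Michael addition of the phenol then closes the ring and the route is rejoined at 14.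

Step 7. Alkylation of the hindered, hydrogen-bonded phenoxide may be slow, and intermolecular acetal formation (oligomeric formals) may outrun the second, ring-forming O-alkylation. The fallback sets out from 10, which is heated with N,N-dimethylformamide dimethyl acetal in toluene to give the enaminone F3. This cyclises with loss of the amine to the isoflavone F4. Conjugate reduction of the chromone double bond with LiBH(s-Bu)3 in THF at −78 °C and protonation of the enolate rejoins the route at 14.

Step 6. The acid may also remove other MOM groups, and a ring B phenol freed in this way can undergo cyclodehydration onto the ketone to form a benzofuran. The fallback differentiates O1 before the two halves are joined and sets out from 8. Both MOM groups of 8 are removed (HCl, MeOH, 40 °C) to give the dihydroxy ketone F5. Its non-chelated 4-hydroxyl alone is re-protected (MOMCl, K2CO3, acetone) to give the hydroxy ketone F6. The chelated 2-hydroxyl is masked as the tetrahydropyranyl ether F7 (3,4-dihydro-2H-pyran, PPTS, CH2Cl2). α-Arylation of F7 with 6 under the conditions of step 5 gives the diaryl ketone F8. Mild methanolysis (PPTS, MeOH, rt) cleaves only the tetrahydropyranyl acetal and rejoins the route at 10.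

Further compounds
F1 | step 8 | 2-[2,4-bis(methoxymethoxy)-3-(3-methylbut-2-en-1-yl)phenyl]-3-(diethylamino)-1-[2-hydroxy-4-(methoxymethoxy)-3-(3-methylbut-2-en-1-yl)phenyl]propan-1-one | CCN(CC)CC(C(=O)c1ccc(OCOC)c(CC=C(C)C)c1O)c1ccc(OCOC)c(CC=C(C)C)c1OCOC
F2 | step 8 | 2-[2,4-bis(methoxymethoxy)-3-(3-methylbut-2-en-1-yl)phenyl]-1-[2-hydroxy-4-(methoxymethoxy)-3-(3-methylbut-2-en-1-yl)phenyl]prop-2-en-1-one | C=C(C(=O)c1ccc(OCOC)c(CC=C(C)C)c1O)c1ccc(OCOC)c(CC=C(C)C)c1OCOC
F3 | step 7 | 2-[2,4-bis(methoxymethoxy)-3-(3-methylbut-2-en-1-yl)phenyl]-3-(dimethylamino)-1-[2-hydroxy-4-(methoxymethoxy)-3-(3-methylbut-2-en-1-yl)phenyl]prop-2-en-1-one | CN(C)C=C(C(=O)c1ccc(OCOC)c(CC=C(C)C)c1O)c1ccc(OCOC)c(CC=C(C)C)c1OCOC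
F4 | step 7 | 3-[2,4-bis(methoxymethoxy)-3-(3-methylbut-2-en-1-yl)phenyl]-7-(methoxymethoxy)-8-(3-methylbut-2-en-1-yl)-4H-chromen-4-one | O=c1c(-c2ccc(OCOC)c(CC=C(C)C)c2OCOC)coc2c(CC=C(C)C)c(OCOC)ccc12
F5 | step 6 | 1-[2,4-dihydroxy-3-(3-methylbut-2-en-1-yl)phenyl]ethan-1-one | CC(=O)c1ccc(O)c(CC=C(C)C)c1O
F6 | step 6 | 1-[2-hydroxy-4-(methoxymethoxy)-3-(3-methylbut-2-en-1-yl)phenyl]ethan-1-one | CC(=O)c1ccc(OCOC)c(CC=C(C)C)c1O
F7 | step 6 | 1-[4-(methoxymethoxy)-3-(3-methylbut-2-en-1-yl)-2-(oxan-2-yloxy)phenyl]ethan-1-one | CC(=O)c1ccc(OCOC)c(CC=C(C)C)c1OC1CCCCO1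
F8 | step 6 | 2-[2,4-bis(methoxymethoxy)-3-(3-methylbut-2-en-1-yl)phenyl]-1-[4-(methoxymethoxy)-3-(3-methylbut-2-en-1-yl)-2-(oxan-2-yloxy)phenyl]ethan-1-one | O=C(Cc1ccc(OCOC)c(CC=C(C)C)c1OCOC)c1ccc(OCOC)c(CC=C(C)C)c1OC1CCCCO1
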